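## Retrosynthetic overview

1. The trimer is cut at the two interflavan bonds: top C4–mid C8 (last C–C bond, biomimetic SN1 arylation steered by a C3 acyloxy group, gives 4β) and mid C4–bottom C8 (aryl-cerium addition to a 4-ketone, then ionic hydrogenation, gives 4α).
2. Both 5-deoxy units come from one chroman, 14, whose pyran ring C is closed between C2 and C3 by a Prins cyclization of an O1=C2 aryloxycarbenium ion onto a (Z)-styrenyl enol pivalate.
3. Enabling feature: the ether oxygen on C7 of ring A is para to C4a, so C4 can carry the positive charge (p-quinone-methide-type benzylic cation) while C3, the carbon that bears the future 3-OH, bonds to C2. The C3 acyloxy group then captures C4.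
4. Ring order: ring C of the 5-deoxy unit (step 5, used twice), then the mid–bottom union, then the top–mid union. Rings A and B are bought as arenes; the bottom unit is (−)-epicatechin.
5. Bromine at C6 of every A ring and a free 7-OH on the mid unit direct the last bond to mid C8; all masks leave in steps 14 and 15.

Key step: step 5

Remarks on the chemistry: α is the face of a C ring that carries its 2-aryl group, β the other face; every unit is 2R. Compounds 1, 6 and 18 are taken as purchasable. The antipode of the chiral acid in step 5 that gives the 2R series has to be found by screening.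

## Route

Step 1
Reactants: 1 5-bromo-2,4-dihydroxybenzaldehyde; 2 4-methoxybenzyl chloride
Product: 3 5-bromo-2-hydroxy-4-[(4-methoxybenzyl)oxy]benzaldehyde
Conditions: NaHCO3, KI (cat.), MeCN, 70 °C
Reagents that add atoms: 4-methoxybenzyl chloride, COc1ccc(CCl)cc1
Why: Williamson etherification; the 4-OH, which is not hydrogen-bonded to the aldehyde and is acidified by the ortho bromine, should be alkylated selectively.

Step 2
Reactants: 3 5-bromo-2-hydroxy-4-[(4-methoxybenzyl)oxy]benzaldehyde; 4 dimethyl (1-diazo-2-oxopropyl)phosphonate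
Product: 5 4-bromo-2-ethynyl-5-[(4-methoxybenzyl)oxy]phenol
Conditions: K2CO3, MeOH, 0 °C → rt
Reagents that add atoms: dimethyl (1-diazo-2-oxopropyl)phosphonate, COP(=O)(OC)C(=[N+]=[N-])C(C)=O
Why: Ohira–Bestmann homologation turns the aldehyde into the terminal alkyne under mild base that the aryl bromide and the PMB ether tolerate.

Step 3
Reactants: 5 4-bromo-2-ethynyl-5-[(4-methoxybenzyl)oxy]phenol; 6 3,4,5-tris(benzyloxy)benzaldehyde; 7 pivaloyl chloride
Product: 9 {4-bromo-2-ethynyl-5-[(4-methoxybenzyl)oxy]phenoxy}[3,4,5-tris(benzyloxy)phenyl]methyl pivalate (racemic acylal), via chloro ester 8 (not isolated)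
Conditions: 6, 7 (slight deficit), ZnCl2 (5 mol%), CH2Cl2, 0 °C → rt; then 5, iPr2NEt, 0 °C → rt
Reagents that add atoms: pivaloyl chloride, CC(C)(C)C(=O)Cl
Why: Lewis-acid-catalysed addition of the acyl chloride to the aldehyde gives the α-chloroalkyl ester, which O-alkylates the phenol (acyloxyalkylation, as with pivaloyloxymethyl chloride) and so installs the O1–C2 bond as an acylal; the acetal carbon is racemic and is flattened in step 5.

Step 4
Reactants: 9 acylal alkyne; 10 pivalic acid
Product: 11 (Z)-2-{5-bromo-4-[(4-methoxybenzyl)oxy]-2-[(pivaloyloxy)(3,4,5-tris(benzyloxy)phenyl)methoxy]phenyl}vinyl pivalate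
Conditions: [RuCl2(p-cymene)]2 (1 mol%), P(4-ClC6H4)3 (3 mol%), DMAP (4 mol%), toluene, 60 °C
Reagents that add atoms: pivalic acid, CC(C)(C)C(=O)O
Why: Ru-catalysed anti-Markovnikov hydro-oxycarbonylation of the terminal alkyne through a Ru-vinylidene should give the (Z)-enol ester; pivalate exchange at the acylal is degenerate, so the acid does no harm there.

Step 5
Reactants: 11 (Z)-enol pivalate acylal
Product: 14 (2R)-2,3-cis-3,4-trans-6-bromo-7-[(4-methoxybenzyl)oxy]-2-[3,4,5-tris(benzyloxy)phenyl]chromane-3,4-diyl dipivalate, via aryloxycarbenium ion 12 (not isolated), via acyloxonium ion 13 (not isolated)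
Conditions: confined chiral imidodiphosphorimidate (IDPi) Brønsted acid (5 mol%), CHCl3, −50 °C
Reagents that add atoms: none
Why: Proposed new method: an enantioselective Prins cyclization of an α-acyloxy ether under a confined chiral Brønsted acid, whose closest known relatives are Lewis-acid Prins cyclizations of α-acetoxy ethers and catalytic asymmetric Prins and oxa-Pictet–Spengler cyclizations of oxocarbenium ion pairs; new are the styrenyl enol ester that attacks through its oxygen-bearing carbon and the acyloxonium termination. The acid ionizes the acylal (pivalic acid leaves) to aryloxycarbenium ion 12, held as an ion pair with the chiral anion, and C3 of the Z-enol pivalate adds to C2 in a 6-endo-trig closure of the pyran ring, because the charge that develops at C4 is taken up by the ring-A ether oxygen para to C4a, which should override the enol-ester polarity that would lead 5-exo to a benzofuran. The cation at C4 is captured at once by the carbonyl oxygen of the C3 pivalate (5-membered closure of the temporary cis-fused dioxolanylium ring of 13), and the pivalic acid set free in the first event opens this ion at C4 from the β-face and returns the proton, so the step is a catalytic isomerization. C2 and C3: the half-chair puts the 2-aryl group of the E-oxocarbenium equatorial and the Z-configured OPiv axial, hence 2,3-cis, and the chiral anion pocket selects the enantiotopic face (2R series). C4: anti opening of the acyloxonium gives 3,4-trans, but this centre is ionized again in steps 6 and 13 and need not be uniform. The step needs 6-endo over 5-exo closure and an intact Z-olefin: the para oxygen secures the first, the faster ionization of the acylal compared with alkene protonation at −50 °C the second, and the bromine on ring A suppresses intermolecular Friedel–Crafts attack.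

Step 6
Reactants: 14 trans-dipivalate; 15 water
Product: 16 (2R)-2,3-cis-3,4-cis-6-bromo-4-hydroxy-7-[(4-methoxybenzyl)oxy]-2-[3,4,5-tris(benzyloxy)phenyl]chroman-3-yl pivalate
Conditions: TsOH·H2O (10 mol%), THF–H2O 9:1, rt
Reagents that add atoms: water, O
Why: SN1 solvolysis of the benzylic C4 pivalate with anchimeric help from the trans C3 pivalate; water opens ion 13 through the ortho acid, which should leave the axial C3 ester and the C4 alcohol (a C4 epimer would serve equally, since C4 becomes sp2 in step 7).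

Step 7
Reactants: 16 cis-hydroxy pivalate
Product: 17 (2R)-2,3-cis-6-bromo-7-[(4-methoxybenzyl)oxy]-4-oxo-2-[3,4,5-tris(benzyloxy)phenyl]chroman-3-yl pivalate
Conditions: Dess–Martin periodinane, CH2Cl2, 0 °C → rt
Reagents that add atoms: none
Why: Dess–Martin oxidation of the benzylic alcohol under non-basic conditions should preserve the epimerizable cis C3 ester.

Step 8
Reactants: 18 (−)-epicatechin; 19 benzyl bromide
Product: 20 3,5,7,3',4'-penta-O-benzyl-(−)-epicatechin
Conditions: NaH, DMF, 0 °C → rt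
Reagents that add atoms: benzyl bromide, BrCc1ccccc1
Why: Williamson perbenzylation of the four phenols and the C3 alcohol; no stereocenter is touched.

Step 9
Reactants: 20 penta-O-benzyl-(−)-epicatechin; 21 N-bromosuccinimide
Product: 22 8-bromo-3,5,7,3',4'-penta-O-benzyl-(−)-epicatechin
Conditions: CH2Cl2, −40 → 0 °C
Reagents that add atoms: N-bromosuccinimide, O=C1CCC(=O)N1Br
Why: Electrophilic aromatic bromination at C8 of the phloroglucinol-type ring A, the position known to react first in benzylated epicatechin.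

Step 10
Reactants: 22 8-bromo-penta-O-benzyl-(−)-epicatechin; 17 ketone
Product: 25 tertiary alcohol (17 with 4α-OH and the C8 of penta-O-benzylepicatechin at 4β), via aryllithium 23 (not isolated), via arylcerium dichloride 24 (not isolated)
Conditions: t-BuLi (2 equiv), THF, −78 °C; CeCl3, −78 °C; then 17; AcOH quench at −78 °C
Reagents that add atoms: none
Why: Br/Li exchange, transmetalation to the weakly basic organocerium and 1,2-addition to the ketone should avoid enolization at C3 and attack on the hindered pivalate; addition anti to the α groups at C2 and C3 is expected, but the new centre is ionized again in step 12.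

Step 11
Reactants: 25 tertiary alcohol; 21 N-bromosuccinimide
Product: 26 tertiary alcohol 25 brominated at C6 of the epicatechin unit
Conditions: CH2Cl2, −40 → 0 °C
Reagents that add atoms: N-bromosuccinimide, O=C1CCC(=O)N1Br
Why: Electrophilic bromination at the only free position of the phloroglucinol ring, which is far more reactive than the brominated, PMB-capped mid ring; the bromine blocks bottom C6 for step 13.

Step 12
Reactants: 26 brominated tertiary alcohol
Product: 27 dimer phenol: 6-bromo-7-hydroxy-3-O-pivaloyl-3',4',5'-tri-O-benzyl-epirobinetinidol-(4α→8)-6-bromo-penta-O-benzyl-epicatechin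
Conditions: Bu3SnH, CF3CO2H, CH2Cl2, 0 °C → rt
Reagents that add atoms: none
Why: Ionic hydrogenation: the acid ionizes the doubly benzylic tertiary alcohol and the tin hydride delivers hydride to the β-face, anti to the 2-aryl and 3-pivaloyloxy groups, which sets mid C4 with the aryl group α (3,4-cis) as known for 4-aryl-epicatechin-4-ols, while the same acid cleaves the PMB ether and the hydride reduces its cation.

Step 13
Reactants: 14 trans-dipivalate; 27 dimer phenol
Product: 28 protected trimer (top unit 4β→8 mid unit; top 3-OPiv and 7-OPMB; mid 3-OPiv and free 7-OH; Br at C6 of all three A rings)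
Conditions: TMSOTf (0.2 equiv), 4 Å MS, CH2Cl2, −78 → −40 °C
Reagents that add atoms: none
Why: Biomimetic interflavan bond formation (SN1 Friedel–Crafts alkylation): the acid regenerates acyloxonium ion 13, which C8 of the mid unit, the only free position ortho to the free 7-OH, should open at C4 from the β-face to give the 4β→8 (3,4-trans) bond.

Step 14
Reactants: 28 protected trimer
Product: 29 trimer with free 3-OH on the top and mid units
Conditions: DIBAL-H, CH2Cl2, −78 → 0 °C; Rochelle salt work-up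
Reagents that add atoms: none
Why: Reductive cleavage of the two hindered pivalates; benzyl and PMB ethers and aryl bromides are inert to DIBAL-H.

Step 15
Reactants: 29 trimer with free 3-OH groups
Product: 30 CNP0115797.2
Conditions: H2 (1 atm), Pd(OH)2/C, NaOAc, THF–MeOH–H2O, rt
Reagents that add atoms: none
Why: Hydrogenolysis should cleave the eleven benzyl ethers and the PMB ether and hydrodehalogenate the three aryl bromides, with acetate buffering HBr so that the acid-labile interflavan bonds survive.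

## Compound list

1 | 5-bromo-2,4-dihydroxybenzaldehyde | O=Cc1cc(Br)c(O)cc1O | starting material
2 | 4-methoxybenzyl chloride | COc1ccc(CCl)cc1 | starting material
3 | 5-bromo-2-hydroxy-4-[(4-methoxybenzyl)oxy]benzaldehyde | O=Cc1cc(Br)c(OCc2ccc(OC)cc2)cc1O | intermediate
4 | dimethyl (1-diazo-2-oxopropyl)phosphonate | COP(=O)(OC)C(=[N+]=[N-])C(C)=O | starting material
5 | 4-bromo-2-ethynyl-5-[(4-methoxybenzyl)oxy]phenol | C#Cc1cc(Br)c(OCc2ccc(OC)cc2)cc1O | intermediate
6 | 3,4,5-tris(benzyloxy)benzaldehyde | O=Cc1cc(OCc2ccccc2)c(OCc2ccccc2)c(OCc2ccccc2)c1 | starting material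
7 | pivaloyl chloride | CC(C)(C)C(=O)Cl | starting material
8 | chloro[3,4,5-tris(benzyloxy)phenyl]methyl pivalate (racemic, not isolated) | CC(C)(C)C(=O)OC(Cl)c1cc(OCc2ccccc2)c(OCc2ccccc2)c(OCc2ccccc2)c1 | intermediate
9 | {4-bromo-2-ethynyl-5-[(4-methoxybenzyl)oxy]phenoxy}[3,4,5-tris(benzyloxy)phenyl]methyl pivalate (racemic) | C#Cc1cc(Br)c(OCc2ccc(OC)cc2)cc1OC(OC(=O)C(C)(C)C)c1cc(OCc2ccccc2)c(OCc2ccccc2)c(OCc2ccccc2)c1 | intermediate
10 | pivalic acid | CC(C)(C)C(=O)O | starting material
11 | (Z)-2-{5-bromo-4-[(4-methoxybenzyl)oxy]-2-[(pivaloyloxy)(3,4,5-tris(benzyloxy)phenyl)methoxy]phenyl}vinyl pivalate (racemic at the acetal carbon) | CC(C)(C)C(=O)O/C=C\c1cc(Br)c(OCc2ccc(OC)cc2)cc1OC(OC(=O)C(C)(C)C)c1cc(OCc2ccccc2)c(OCc2ccccc2)c(OCc2ccccc2)c1 | intermediate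
12 | aryloxycarbenium ion formed from 11 by loss of pivalate (not isolated) | CC(C)(C)C(=O)O/C=C\c1cc(Br)c(OCc2ccc(OC)cc2)cc1[O+]=Cc1cc(OCc2ccccc2)c(OCc2ccccc2)c(OCc2ccccc2)c1 | intermediate
13 | cis-fused 2-tert-butyl-1,3-dioxolan-2-ylium ion across O3 and O4 of the (2R)-chroman, both oxygens α (not isolated) | COc1ccc(COc2c(Br)cc3c(c2)O[C@H](c2cc(OCc4ccccc4)c(OCc4ccccc4)c(OCc4ccccc4)c2)[C@@H]2OC(C(C)(C)C)=[O+][C@H]32)cc1 | intermediate
14 | (2R)-2,3-cis-3,4-trans-6-bromo-7-[(4-methoxybenzyl)oxy]-2-[3,4,5-tris(benzyloxy)phenyl]chromane-3,4-diyl dipivalate (2-aryl α, 3-OPiv α, 4-OPiv β) | COc1ccc(COc2c(Br)cc3c(c2)O[C@H](c2cc(OCc4ccccc4)c(OCc4ccccc4)c(OCc4ccccc4)c2)[C@H](OC(=O)C(C)(C)C)[C@H]3OC(=O)C(C)(C)C)cc1 | intermediate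
15 | water | O | starting material
16 | (2R)-2,3-cis-3,4-cis-6-bromo-4-hydroxy-7-[(4-methoxybenzyl)oxy]-2-[3,4,5-tris(benzyloxy)phenyl]chroman-3-yl pivalate (all three substituents α) | COc1ccc(COc2c(Br)cc3c(c2)O[C@H](c2cc(OCc4ccccc4)c(OCc4ccccc4)c(OCc4ccccc4)c2)[C@H](OC(=O)C(C)(C)C)[C@@H]3O)cc1 | intermediate
17 | (2R)-2,3-cis-6-bromo-7-[(4-methoxybenzyl)oxy]-4-oxo-2-[3,4,5-tris(benzyloxy)phenyl]chroman-3-yl pivalate | COc1ccc(COc2c(Br)cc3c(c2)O[C@H](c2cc(OCc4ccccc4)c(OCc4ccccc4)c(OCc4ccccc4)c2)[C@H](OC(=O)C(C)(C)C)C3=O)cc1 | intermediate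
18 | (−)-epicatechin, (2R,3R) | Oc1cc(O)c2c(c1)O[C@H](c1ccc(O)c(O)c1)[C@H](O)C2 | starting material
19 | benzyl bromide | BrCc1ccccc1 | starting material
20 | 3,5,7,3',4'-penta-O-benzyl-(−)-epicatechin | C(Oc1cc(OCc3ccccc3)c2c(c1)O[C@H](c1ccc(OCc3ccccc3)c(OCc3ccccc3)c1)[C@H](OCc1ccccc1)C2)c1ccccc1 | intermediate
21 | N-bromosuccinimide | O=C1CCC(=O)N1Br | starting material
22 | 8-bromo-3,5,7,3',4'-penta-O-benzyl-(−)-epicatechin | C(Oc1cc(OCc3ccccc3)c2c(c1Br)O[C@H](c1ccc(OCc3ccccc3)c(OCc3ccccc3)c1)[C@H](OCc1ccccc1)C2)c1ccccc1 | intermediate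
23 | 8-lithio-3,5,7,3',4'-penta-O-benzyl-(−)-epicatechin (not isolated) | C(Oc1cc(OCc3ccccc3)c2c(c1[Li])O[C@H](c1ccc(OCc3ccccc3)c(OCc3ccccc3)c1)[C@H](OCc1ccccc1)C2)c1ccccc1 | intermediate
24 | 8-(dichlorocerio)-3,5,7,3',4'-penta-O-benzyl-(−)-epicatechin (not isolated) | C(Oc1cc(OCc3ccccc3)c2c(c1[Ce](Cl)Cl)O[C@H](c1ccc(OCc3ccccc3)c(OCc3ccccc3)c1)[C@H](OCc1ccccc1)C2)c1ccccc1 | intermediate
25 | tertiary alcohol: chroman of 17 with 4α-OH and, at 4β, C8 of penta-O-benzyl-(−)-epicatechin | COc1ccc(COc2c(Br)cc3c(c2)O[C@H](c2cc(OCc4ccccc4)c(OCc4ccccc4)c(OCc4ccccc4)c2)[C@H](OC(=O)C(C)(C)C)[C@@]3(O)c2c(OCc4ccccc4)cc(OCc4ccccc4)c3c2O[C@H](c2ccc(OCc4ccccc4)c(OCc4ccccc4)c2)[C@H](OCc2ccccc2)C3)cc1 | intermediate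
26 | 25 with bromine at C6 of the epicatechin unit | COc1ccc(COc2c(Br)cc3c(c2)O[C@H](c2cc(OCc4ccccc4)c(OCc4ccccc4)c(OCc4ccccc4)c2)[C@H](OC(=O)C(C)(C)C)[C@@]3(O)c2c(OCc4ccccc4)c(Br)c(OCc4ccccc4)c3c2O[C@H](c2ccc(OCc4ccccc4)c(OCc4ccccc4)c2)[C@H](OCc2ccccc2)C3)cc1 | intermediate
27 | dimer phenol: 6-bromo-7-hydroxy-3-O-pivaloyl-3',4',5'-tri-O-benzyl-epirobinetinidol-(4α→8)-6-bromo-3,5,7,3',4'-penta-O-benzyl-epicatechin (mid unit all-cis) | Oc1c(Br)cc2c(c1)O[C@H](c1cc(OCc3ccccc3)c(OCc3ccccc3)c(OCc3ccccc3)c1)[C@H](OC(=O)C(C)(C)C)[C@@H]2c1c(OCc3ccccc3)c(Br)c(OCc3ccccc3)c2c1O[C@H](c1ccc(OCc3ccccc3)c(OCc3ccccc3)c1)[C@H](OCc1ccccc1)C2 | intermediate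
28 | protected trimer: top unit (6-Br, 7-OPMB, 3-OPiv, tri-O-benzyl B ring; 2,3-cis-3,4-trans) bonded 4β→8 to dimer 27 | COc1ccc(COc2c(Br)cc3c(c2)O[C@H](c2cc(OCc4ccccc4)c(OCc4ccccc4)c(OCc4ccccc4)c2)[C@H](OC(=O)C(C)(C)C)[C@H]3c2c(O)c(Br)cc3c2O[C@H](c2cc(OCc4ccccc4)c(OCc4ccccc4)c(OCc4ccccc4)c2)[C@H](OC(=O)C(C)(C)C)[C@@H]3c2c(OCc4ccccc4)c(Br)c(OCc4ccccc4)c3c2O[C@H](c2ccc(OCc4ccccc4)c(OCc4ccccc4)c2)[C@H](OCc2ccccc2)C3)cc1 | intermediate
29 | trimer 28 with both pivalates replaced by OH | COc1ccc(COc2c(Br)cc3c(c2)O[C@H](c2cc(OCc4ccccc4)c(OCc4ccccc4)c(OCc4ccccc4)c2)[C@H](O)[C@H]3c2c(O)c(Br)cc3c2O[C@H](c2cc(OCc4ccccc4)c(OCc4ccccc4)c(OCc4ccccc4)c2)[C@H](O)[C@@H]3c2c(OCc4ccccc4)c(Br)c(OCc4ccccc4)c3c2O[C@H](c2ccc(OCc4ccccc4)c(OCc4ccccc4)c2)[C@H](OCc2ccccc2)C3)cc1 | intermediate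
30 | CNP0115797.2, epirobinetinidol-(4β→8)-epirobinetinidol-(4α→8)-epicatechin | Oc1ccc2c(c1)O[C@H](c1cc(O)c(O)c(O)c1)[C@H](O)[C@H]2c1c(O)ccc2c1O[C@H](c1cc(O)c(O)c(O)c1)[C@H](O)[C@@H]2c1c(O)cc(O)c2c1O[C@H](c1ccc(O)c(O)c1)[C@H](O)C2 | target

## Step count and risks

Total step count: 15. Longest linear sequence: 13 steps (1–7, then 10–15).

Steps most likely to fail:

Step 5 (proposed new method). The chiral ion pair may discriminate the two faces poorly. The enol ester may react with its normal polarity and close 5-exo to a benzofuran. The Z-olefin may isomerize before cyclization. The acid may stay bound as the acyloxonium salt and stop turning over.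
The fallback sets out from aldehyde 6 and comes back at alcohol 16. Commercial 1-(5-bromo-2,4-dihydroxyphenyl)ethanone is etherified with 2 (K2CO3, acetone) to 1-{5-bromo-2-hydroxy-4-[(4-methoxybenzyl)oxy]phenyl}ethanone F1. Claisen–Schmidt condensation of F1 with 6 (KOH, EtOH) should give the chalcone F2. Algar–Flynn–Oyamada oxidation (H2O2, NaOH) should give the flavonol F3, and pivaloylation (7, Et3N, DMAP) the flavonol pivalate F4. Asymmetric hydrogenation of the C2=C3 and C4=O bonds of F4 with a chiral Ru–NHC catalyst, a reaction established for flavones, adds hydrogen to one face and should give the all-cis alcohol 16. 16 is oxidized to 17 as in step 7, and in step 13 it takes the place of 14, since TMSOTf ionizes its C4–OH to the same ion 13.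

Step 13. C8 of the mid unit is flanked by O1 and the 7-OH inside a crowded dimer, so C-alkylation may be slow. The phenol oxygen or the acyl carbon of ion 13 may be attacked instead. Prolonged acid may cleave the mid–bottom bond or the PMB ether.
The fallback sets out from 14 and comes back at 28. Thiolysis of 14 with benzyl mercaptan (BF3·OEt2, CH2Cl2, −20 °C) passes through ion 13 and should give the 4β-benzylthio ether F5. F5 and 27 are then joined by thiophilic activation with AgBF4 (THF, 0 °C), a known near-neutral way to form interflavan bonds with free phenolic nucleophiles, to give 28.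

Step 10. The organometallic may enolize the α-acyloxy ketone and epimerize C3. The new alkoxide may take over the pivaloyl group. The aryl bromide of 17 may enter halogen–metal exchange.
The fallback sets out from 17 and 20 and comes back at 27; it uses no organometallic. 17 is activated with TMSOTf (CH2Cl2, −40 °C) in the presence of 20, whose C8 should attack the C4 cation (Friedel–Crafts hydroxyalkylation). Bu3SnH is then added to reduce the diarylmethyl cation from the β-face (ionic hydrogenation), giving the 4α→8 dimer F6 with the PMB ether intact. NBS brominates bottom C6 to F7, and CF3CO2H/Bu3SnH removes the PMB group to give 27.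

Further compounds
F1 | step 5 | 1-{5-bromo-2-hydroxy-4-[(4-methoxybenzyl)oxy]phenyl}ethanone | CC(=O)c1cc(Br)c(OCc2ccc(OC)cc2)cc1O
F2 | step 5 | (E)-1-{5-bromo-2-hydroxy-4-[(4-methoxybenzyl)oxy]phenyl}-3-[3,4,5-tris(benzyloxy)phenyl]prop-2-en-1-one | O=C(/C=C/c1cc(OCc2ccccc2)c(OCc2ccccc2)c(OCc2ccccc2)c1)c1cc(Br)c(OCc2ccc(OC)cc2)cc1O
F3 | step 5 | 6-bromo-3-hydroxy-7-[(4-methoxybenzyl)oxy]-2-[3,4,5-tris(benzyloxy)phenyl]-4H-chromen-4-one | COc1ccc(COc2cc3oc(-c4cc(OCc5ccccc5)c(OCc5ccccc5)c(OCc5ccccc5)c4)c(O)c(=O)c3cc2Br)cc1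
F4 | step 5 | 6-bromo-7-[(4-methoxybenzyl)oxy]-4-oxo-2-[3,4,5-tris(benzyloxy)phenyl]-4H-chromen-3-yl pivalate | COc1ccc(COc2cc3oc(-c4cc(OCc5ccccc5)c(OCc5ccccc5)c(OCc5ccccc5)c4)c(OC(=O)C(C)(C)C)c(=O)c3cc2Br)cc1
F5 | step 13 | (2R)-2,3-cis-3,4-trans-4-(benzylthio)-6-bromo-7-[(4-methoxybenzyl)oxy]-2-[3,4,5-tris(benzyloxy)phenyl]chroman-3-yl pivalate | COc1ccc(COc2c(Br)cc3c(c2)O[C@H](c2cc(OCc4ccccc4)c(OCc4ccccc4)c(OCc4ccccc4)c2)[C@H](OC(=O)C(C)(C)C)[C@H]3SCc2ccccc2)cc1
F6 | step 10 | 6-bromo-7-O-(4-methoxybenzyl)-3-O-pivaloyl-3',4',5'-tri-O-benzyl-epirobinetinidol-(4α→8)-3,5,7,3',4'-penta-O-benzyl-epicatechin | COc1ccc(COc2c(Br)cc3c(c2)O[C@H](c2cc(OCc4ccccc4)c(OCc4ccccc4)c(OCc4ccccc4)c2)[C@H](OC(=O)C(C)(C)C)[C@@H]3c2c(OCc4ccccc4)cc(OCc4ccccc4)c3c2O[C@H](c2ccc(OCc4ccccc4)c(OCc4ccccc4)c2)[C@H](OCc2ccccc2)C3)cc1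
F7 | step 10 | F6 with bromine at C6 of the epicatechin unit | COc1ccc(COc2c(Br)cc3c(c2)O[C@H](c2cc(OCc4ccccc4)c(OCc4ccccc4)c(OCc4ccccc4)c2)[C@H](OC(=O)C(C)(C)C)[C@@H]3c2c(OCc4ccccc4)c(Br)c(OCc4ccccc4)c3c2O[C@H](c2ccc(OCc4ccccc4)c(OCc4ccccc4)c2)[C@H](OCc2ccccc2)C3)cc1
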